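## Retrosynthetic overview

1. Target ⇒ two aromatic Claisen disconnections (C8–CH2 and C2'–CH2). Both prenyl groups are stored as O-(1,1-dimethylallyl) ethers on O7 and O3' of an (S)-hesperetin bis-ether and moved to carbon in one last operation. This is late C-prenylation of the finished flavanone, as in the plant.
2. (S)-Flavanone bis-ether ⇒ O1–C2 disconnection. This is a chalcone-isomerase-type, catalyst-controlled 6-endo oxa-Michael closure of an achiral 2',6'-dihydroxychalcone. Its A ring is locally symmetric, so ring closure has no 6/8 ambiguity.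
3. Chalcone ⇒ obtained not by aldol condensation but by unzipping (retro-oxa-Michael) the bis-ether of cheap racemic hesperetin, which is made with a tert-prenyl carbonate under Pd(0).
4. Ring order: rings A and B are bought. The dihydropyranone ring C is the only ring formed (step 2), and it carries the only stereocentre.

Assumption: commercial hesperetin is the racemate (its configuration is erased in step 1 anyway), and carbonate 2 is bought as a catalogue reagent.
Assumption: the catalyst pseudo-enantiomer that leads to 2S (both are commercial) is assigned by CD or chiral HPLC after a test reaction.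

## Route

Step 1
Reactants: 1 (±)-hesperetin; 2 tert-butyl (2-methylbut-3-en-2-yl) carbonate (2.3 equiv)
Product: 5 (E)-2',6'-dihydroxy-4-methoxy-3,4'-bis(1,1-dimethylallyloxy)chalcone, via flavanone bis-ether 3 (not isolated), via dipotassium chalconate 4 (not isolated)
Conditions: Pd(PPh3)4 (5 mol %), THF, 0–5 °C, 8 h; then degassed 4 M aq KOH–EtOH, 0 °C → rt, 1 h, Ar; toluene wash; AcOH to pH 6, 0 °C; crystallise (no silica)
Reagents that add atoms: tert-butyl (2-methylbut-3-en-2-yl) carbonate, C=CC(C)(C)OC(=O)OC(C)(C)C
Why: In a Pd-catalysed decarboxylative Tsuji–Trost O-allylation the phenoxides of the two acidic OH groups (7-OH and 3'-OH, the chelated 5-OH staying free) attack the more substituted end of the 1,1-dimethyl-π-allyl-Pd cation under kinetic control to give the tertiary ethers, after which KOH opens the pyranone by E1cB retro-oxa-Michael (the alkali ring opening known for 7-O-substituted hesperetins such as hesperidin) to the E-chalcone dianion, erasing C2, and cold buffering to pH 6 releases the neutral chalcone without cleaving the acid-labile ethers.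

Step 2
Reactants: 5 (E)-2',6'-dihydroxy-4-methoxy-3,4'-bis(1,1-dimethylallyloxy)chalcone
Product: 6 (2S)-5-hydroxy-4'-methoxy-7,3'-bis(1,1-dimethylallyloxy)flavanone
Conditions: quinine- or quinidine-derived epi-9-amino-9-deoxy 3,5-(CF3)2C6H3-thiourea (10 mol %, pseudo-enantiomer chosen for the 2S configuration), toluene, 4 Å MS, −20 °C, 48–72 h; short silica plug; recrystallise
Reagents that add atoms: none
Why: Proposed new method: this is a chalcone-isomerase-mimetic enantioselective 6-endo-trig intramolecular oxa-Michael addition in which the quinuclidine nitrogen deprotonates the non-chelated ortho-OH while the thiourea hydrogen-bonds the carbonyl/enolate oxygen from the same face, so that the phenoxide reaches one face of Cβ and sets C2 as S, the second, chelated ortho-OH holding the enone coplanar and making closure much faster and practically irreversible compared with simple 2'-hydroxychalcones (hence −20 °C and no racemic background in toluene), the two ortho-OH groups being equivalent so that no regioisomer can form, and the closest known reaction type being the cinchona-thiourea-catalysed asymmetric oxa-Michael cyclisation of 2'-hydroxychalcones and of their α-carboxylate-activated analogues to flavanones.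

Step 3
Reactants: 6 (2S)-5-hydroxy-4'-methoxy-7,3'-bis(1,1-dimethylallyloxy)flavanone
Product: 9 (2S)-5,7,3'-trihydroxy-4'-methoxy-8,2'-diprenylflavanone (target), via 5-O-TMS ether 7 (not isolated), via tris-TMS ether 8 (not isolated)
Conditions: BSA (N,O-bis(trimethylsilyl)acetamide, 5 equiv), o-xylene, 70 °C, 30 min, then 140 °C, 6 h, Ar; cool; MeOH, citric acid (5 mol %), rt, 30 min
Reagents that add atoms: none
Why: Two aromatic Claisen [3,3] rearrangements turn the 1,1-dimethylallyl aryl ethers into linear ortho-prenyl groups, ring B having only C2' free (C4' carries OMe) and ring A being steered to C8 because prior silylation of the chelated 5-OH removes the OH···O=C bond fixation that favours C6 and leaves the O1–C8a=C4a–C4=O vinylogous-ester bond fixation that sends 7-allyloxy-chromanones and -coumarins to C8, while BSA traps the new phenols and keeps the medium neutral and aprotic so that C2 cannot open by retro-oxa-Michael and stays S, and mild methanolysis then removes the three TMS groups.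

## Compound list

1 | (±)-hesperetin (5,7,3'-trihydroxy-4'-methoxyflavanone, racemic) | COc1ccc(C2CC(=O)c3c(O)cc(O)cc3O2)cc1O | starting material
2 | tert-butyl (2-methylbut-3-en-2-yl) carbonate | C=CC(C)(C)OC(=O)OC(C)(C)C | starting material
3 | (±)-5-hydroxy-4'-methoxy-7,3'-bis(1,1-dimethylallyloxy)flavanone | COc1ccc(C2CC(=O)c3c(O)cc(OC(C)(C)C=C)cc3O2)cc1OC(C)(C)C=C | intermediate
4 | dipotassium 2',6'-diphenolate of chalcone 5 | COc1ccc(/C=C/C(=O)c2c([O-])cc(OC(C)(C)C=C)cc2[O-])cc1OC(C)(C)C=C.[K+].[K+] | intermediate
5 | (E)-1-[2,6-dihydroxy-4-(2-methylbut-3-en-2-yloxy)phenyl]-3-[4-methoxy-3-(2-methylbut-3-en-2-yloxy)phenyl]prop-2-en-1-one | COc1ccc(/C=C/C(=O)c2c(O)cc(OC(C)(C)C=C)cc2O)cc1OC(C)(C)C=C | intermediate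
6 | (2S)-5-hydroxy-4'-methoxy-7,3'-bis(1,1-dimethylallyloxy)flavanone | COc1ccc([C@@H]2CC(=O)c3c(O)cc(OC(C)(C)C=C)cc3O2)cc1OC(C)(C)C=C | intermediate
7 | (2S)-5-(trimethylsilyloxy)-4'-methoxy-7,3'-bis(1,1-dimethylallyloxy)flavanone | COc1ccc([C@@H]2CC(=O)c3c(O[Si](C)(C)C)cc(OC(C)(C)C=C)cc3O2)cc1OC(C)(C)C=C | intermediate
8 | (2S)-5,7,3'-tris(trimethylsilyloxy)-4'-methoxy-8,2'-diprenylflavanone | COc1ccc([C@@H]2CC(=O)c3c(O[Si](C)(C)C)cc(O[Si](C)(C)C)c(CC=C(C)C)c3O2)c(CC=C(C)C)c1O[Si](C)(C)C | intermediate
9 | (2S)-5,7-dihydroxy-2-[3-hydroxy-4-methoxy-2-(3-methylbut-2-enyl)phenyl]-8-(3-methylbut-2-enyl)chroman-4-one | COc1ccc([C@@H]2CC(=O)c3c(O)cc(O)c(CC=C(C)C)c3O2)c(CC=C(C)C)c1O | target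

## Step count and risks

Total step count: 3. Longest linear sequence: 3 (1 → 5 → 6 → 9).

**Most likely to fail, first: step 2 (level of ee and rate).**
- High ee has not been shown for an unactivated 2',6'-dihydroxychalcone.
- Any racemic 3 left in 5 ends up in 6 and lowers its ee, so 5 must be flavanone-free by NMR.
- The configuration of 6 is checked by CD (2S: negative band near 290 nm, positive near 330 nm).
- Material of low ee is not lost, because KOH as in step 1 returns it to 5.
- Fallback, replacing asymmetric closure by resolution: step 1 is stopped before the KOH stage and 3 is isolated. It is then subjected to a Noyori–Ikariya asymmetric transfer hydrogenation run as a kinetic resolution (Rh– or Ru–TsDPEN, HCO2Na, H2O/EtOAc, rt, about 55 % conversion). The catalyst enantiomer matched to (2R)-3 reduces it to the cis-(2R,4R)-flavan-4-ol F1, and the untouched (2S)-ketone is 6 (at most 50 %). This fallback sets out from 3 and comes back at 6.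

**Second: step 3 (C8 versus C6 on ring A, and retention of ee at 140 °C).**
- The C8 preference rests on bond-fixation reasoning and on chromanone and coumarin analogy, so some 6-prenyl isomer is expected and is removed by chromatography.
- Adventitious enol silylation could open a racemisation path, so the ee is re-measured on 9.
- Fallback, blocking C6 instead of steering the migration: 6 is iodinated ortho to the free chelated 5-OH (BnMe3N·ICl2, CaCO3, CH2Cl2–MeOH, rt) to give the (2S)-6-iodo bis-ether F2. Plain thermolysis (o-xylene, 130 °C) can then deliver the A-ring prenyl only to C8, giving (2S)-6-iodo-8,2'-diprenylhesperetin F3. The iodine flanked by two phenols is then removed by sulfite protodeiodination (Na2SO3, pH 7 phosphate, aq EtOH, 50 °C). This fallback sets out from 6 and comes back at 9.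

**Third: step 1 (branched versus linear ether, C-allylation, premature re-closure).**
- The 7-O tertiary ether is a good leaving group, so Pd(0) can equilibrate it to the linear prenyl ether or to C-prenyl products if the reaction runs warm or long.
- Fallback, avoiding π-allyl chemistry: 1 is O-alkylated with 3-chloro-3-methylbut-1-yne (CuCl2·2H2O 1 mol %, DBU, MeCN, 0 °C) to give the 7,3'-bis(1,1-dimethylpropargyl) ether F4. This is semi-hydrogenated (H2, Lindlar catalyst, quinoline, EtOAc) to 3, and the KOH stage of step 1 then follows unchanged. This fallback sets out from 1 and comes back at 3.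

## Further compounds

F1 | step 2 | (2R,4R)-cis-2-[4-methoxy-3-(2-methylbut-3-en-2-yloxy)phenyl]-7-(2-methylbut-3-en-2-yloxy)chromane-4,5-diol | O[C@@H]1C[C@H](c2ccc(OC)c(OC(C)(C)C=C)c2)Oc2cc(OC(C)(C)C=C)cc(O)c21
F2 | step 3 | (2S)-5-hydroxy-6-iodo-4'-methoxy-7,3'-bis(1,1-dimethylallyloxy)flavanone | COc1ccc([C@@H]2CC(=O)c3c(O)c(I)c(OC(C)(C)C=C)cc3O2)cc1OC(C)(C)C=C
F3 | step 3 | (2S)-5,7,3'-trihydroxy-6-iodo-4'-methoxy-8,2'-diprenylflavanone | COc1ccc([C@@H]2CC(=O)c3c(O)c(I)c(O)c(CC=C(C)C)c3O2)c(CC=C(C)C)c1O
F4 | step 1 | (±)-5-hydroxy-4'-methoxy-7,3'-bis(1,1-dimethylpropargyloxy)flavanone | COc1ccc(C2CC(=O)c3c(O)cc(OC(C)(C)C#C)cc3O2)cc1OC(C)(C)C#C
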